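**Assumptions (one line each)**
- Germacrane numbering is used throughout: C1 ketone, C2=C3 enol ether, C3–O–C10 bridge (the furanone), C4 (Me), C5 (OH), C6 (lactone O), C7, C8 (O-angeloyl), C9 (CH2), C10 (Me), C11(=C13H2), C12 lactone C=O.
- Aldehyde 4 and both enantiomers of the imidazolidinone catalyst are treated as purchasable.
- The sense of induction in the new step 9 is a working model, not a known result; if the (2S,5S) catalyst gives 10S, the (2R,5R) catalyst is used instead.

## Retrosynthetic overview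
1. Target ⇐ C8-OH/C5-OTBS macrocycle 30 by Yamaguchi angeloylation, then desilylation.
2. The 10-membered carbocycle and the α-methylene-γ-lactone (formed last, together) ⇐ intramolecular Cr(II) Barbier 2-(methoxycarbonyl)allylation forming C6–C7 in bromo-enoate aldehyde 28.
3. Bromo-enoate ⇐ Morita–Baylis–Hillman reaction of C7 aldehyde 22; C8–O ⇐ D-proline α-aminoxylation of aldehyde 18.
4. C9–C10 bond and C10 quaternary centre ⇐ new iminium-catalysed dearomative Mukaiyama–Michael addition of 3-silyloxyfuran 16 to acrolein.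
5. 3(2H)-Furanone (formed first) ⇐ Au-catalysed cyclisation of a γ-hydroxy ynone from lactate Weinreb amide 12 and alkyne 7; C4/C5 ⇐ Marshall allenylzinc addition.

## Route

**Step 1**
Reactants: 1 (R)-but-3-yn-2-ol; 2 methanesulfonyl chloride
Product: 3 (R)-but-3-yn-2-yl methanesulfonate
Conditions: MsCl, Et3N, CH2Cl2, −78 → 0 °C
Reagents that add atoms: methanesulfonyl chloride, CS(=O)(=O)Cl
Why: O-sulfonylation; the C–O bond is untouched, so configuration is retained.

**Step 2**
Reactants: 3; 4 2-[(4-methoxybenzyl)oxy]acetaldehyde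
Product: 5 (2S,3S)-1-[(4-methoxybenzyl)oxy]-3-methylpent-4-yn-2-ol
Conditions: Pd(OAc)2 (5 mol %), PPh3 (5 mol %), Et2Zn (3 equiv), THF, −78 → −20 °C
Reagents that add atoms: 2-[(4-methoxybenzyl)oxy]acetaldehyde, O=CCOCc1ccc(OC)cc1
Why: Marshall propargylation: anti-SN2′ oxidative addition gives a chiral allenyl-Pd/Zn species that adds through a cyclic SE2′ transition state, giving the anti homopropargylic alcohol with net inversion at the mesylate carbon; this sets C4 and C5.

**Step 3**
Reactants: 5; 6 tert-butyldimethylsilyl triflate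
Product: 7 tert-butyl({(2S,3S)-1-[(4-methoxybenzyl)oxy]-3-methylpent-4-yn-2-yl}oxy)dimethylsilane
Conditions: TBSOTf, 2,6-lutidine, CH2Cl2, −78 → 0 °C
Reagents that add atoms: TBSOTf, CC(C)(C)[Si](C)(C)OS(=O)(=O)C(F)(F)F
Why: Standard silylation of a hindered secondary alcohol; TBS at O5 survives to the last step.

**Step 4**
Reactants: 8 ethyl (S)-lactate; 9 N,O-dimethylhydroxylamine hydrochloride
Product: 10 (S)-2-hydroxy-N-methoxy-N-methylpropanamide
Conditions: MeNHOMe·HCl, i-PrMgCl, THF, −20 → 0 °C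
Reagents that add atoms: N,O-dimethylhydroxylamine hydrochloride, CNOC.Cl
Why: Weinreb aminolysis of the ester by the magnesium amide.

**Step 5**
Reactants: 10; 11 chlorotriethylsilane
Product: 12 (S)-N-methoxy-N-methyl-2-[(triethylsilyl)oxy]propanamide
Conditions: TESCl, imidazole, DMF, 0 °C → rt
Reagents that add atoms: chlorotriethylsilane, CC[Si](Cl)(CC)CC
Why: Silyl protection of the hydroxyl before acetylide addition; this centre becomes C10 and is re-set in step 9.

**Step 6**
Reactants: 7; 12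
Product: 13 (2S,6S,7S)-7-[(tert-butyldimethylsilyl)oxy]-8-[(4-methoxybenzyl)oxy]-6-methyl-2-[(triethylsilyl)oxy]oct-4-yn-3-one
Conditions: n-BuLi (1.05 equiv), THF, −78 °C; then 12, −78 → −20 °C; NH4Cl
Reagents that add atoms: none (both partners are listed reactants)
Why: Acylation of the lithium acetylide by the Weinreb amide (stable chelate, no over-addition) forms C1–C2.

**Step 7**
Reactants: 13
Product: 14 (2S)-5-{(2R,3S)-3-[(tert-butyldimethylsilyl)oxy]-4-[(4-methoxybenzyl)oxy]butan-2-yl}-2-methylfuran-3(2H)-one (C2 of the ring is epimerisable; its configuration does not matter)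
Conditions: PPTS, MeOH, 0 °C; then Ph3PAuCl/AgOTf (2 mol %), toluene, rt
Reagents that add atoms: none
Why: Selective TES removal, then Au(I)-catalysed 5-endo-dig hydroalkoxylation of the γ-hydroxy ynone forms the 3(2H)-furanone; no amine base is used, so the propargylic C4 centre is not isomerised.

**Step 8**
Reactants: 14; 15 triisopropylsilyl triflate
Product: 16 ({5-[(2R,3S)-3-[(tert-butyldimethylsilyl)oxy]-4-[(4-methoxybenzyl)oxy]butan-2-yl]-2-methylfuran-3-yl}oxy)triisopropylsilane
Conditions: TIPSOTf, Et3N, CH2Cl2, 0 °C; used directly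
Reagents that add atoms: TIPSOTf, CC(C)[Si](OS(=O)(=O)C(F)(F)F)(C(C)C)C(C)C
Why: Soft enolisation and O-silylation toward C10 gives the aromatic 3-silyloxyfuran; C4 is not deprotonated.

**Step 9 (new transformation)**
Reactants: 16; 17 acrolein
Product: 18 3-[(2R)-5-{(2R,3S)-3-[(tert-butyldimethylsilyl)oxy]-4-[(4-methoxybenzyl)oxy]butan-2-yl}-2-methyl-3-oxo-2,3-dihydrofuran-2-yl]propanal
Conditions: acrolein (3 equiv), (2S,5S)-5-benzyl-2-tert-butyl-3-methylimidazolidin-4-one·2,4-dinitrobenzoic acid (20 mol %), H2O (2 equiv), CH2Cl2, −60 → −40 °C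
Reagents that add atoms: acrolein, C=CC=O
Why: Proposed new method: an iminium-catalysed, dearomative Mukaiyama–Michael addition of a 2-alkyl-3-silyloxyfuran to acrolein, in which the chiral iminium makes the β-carbon the only electrophilic site, the furan attacks through C2 (largest HOMO coefficient, α to ring O and β to OSi), and the silyloxocarbenium collapses with water to the 2,2-disubstituted 3(2H)-furanone; the benzyl group blocks one iminium face and the furan is expected to approach in an endo-type open transition state with OTIPS turned away from the tert-butyl group, so one furan π-face bonds and C10 is set as R under catalyst control while C9–C10 is formed; the closest known reactions are imidazolidinone-catalysed Mukaiyama–Michael additions of 2-silyloxyfurans to enals and Lewis-acid aldol reactions of 2-alkyl-3-silyloxyfurans at C2.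

**Step 10**
Reactants: 18; 19 nitrosobenzene
Product: 20 (2R)-5-{(2R,3S)-3-[(tert-butyldimethylsilyl)oxy]-4-[(4-methoxybenzyl)oxy]butan-2-yl}-2-[(2S)-2,3-dihydroxypropyl]-2-methylfuran-3(2H)-one
Conditions: D-proline (20 mol %), PhNO (slow addition), CHCl3, 4 °C; then NaBH4, EtOH, 0 °C; then CuSO4·5H2O (30 mol %), MeOH, rt
Reagents that add atoms: nitrosobenzene, O=Nc1ccccc1 (supplies the O8 oxygen)
Why: Proline-catalysed α-aminoxylation through the enamine with acid-directed delivery of PhN=O (L-proline gives R, so D-proline gives 8S); the aldehyde is then reduced (the vinylogous-ester ketone is inert to NaBH4 at 0 °C) and the N–O bond cleaved by Cu(II).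

**Step 11**
Reactants: 20; 11 chlorotriethylsilane
Product: 21 (2R)-2-{(2S)-2,3-bis[(triethylsilyl)oxy]propyl}-5-{(2R,3S)-3-[(tert-butyldimethylsilyl)oxy]-4-[(4-methoxybenzyl)oxy]butan-2-yl}-2-methylfuran-3(2H)-one
Conditions: TESCl (3 equiv), imidazole, DMAP (cat.), DMF, rt
Reagents that add atoms: chlorotriethylsilane, CC[Si](Cl)(CC)CC
Why: Exhaustive silylation of the diol, set up for selective unmasking of the primary position.

**Step 12**
Reactants: 21
Product: 22 (2S)-3-[(2R)-5-{(2R,3S)-3-[(tert-butyldimethylsilyl)oxy]-4-[(4-methoxybenzyl)oxy]butan-2-yl}-2-methyl-3-oxo-2,3-dihydrofuran-2-yl]-2-[(triethylsilyl)oxy]propanal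
Conditions: (COCl)2 (4 equiv), DMSO (8 equiv), CH2Cl2, −78 → −40 °C; then i-Pr2NEt, −78 → −20 °C
Reagents that add atoms: none
Why: Swern conditions cleave and oxidise a primary TES ether directly to the aldehyde, leaving secondary TES, TBS and PMB ethers intact; the amine is added cold to avoid epimerising C8.

**Step 13**
Reactants: 22; 23 methyl acrylate
Product: 24 methyl (3RS,4S)-3-hydroxy-2-methylidene-5-[(2R)-5-{(2R,3S)-3-[(tert-butyldimethylsilyl)oxy]-4-[(4-methoxybenzyl)oxy]butan-2-yl}-2-methyl-3-oxo-2,3-dihydrofuran-2-yl]-4-[(triethylsilyl)oxy]pentanoate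
Conditions: methyl acrylate (10 equiv), quinuclidine (0.5 equiv), MeOH (0.75 equiv), 0 °C → rt
Reagents that add atoms: methyl acrylate, C=CC(=O)OC
Why: Morita–Baylis–Hillman reaction of an activated α-silyloxy aldehyde attaches C11–C13; the new carbinol centre is removed in step 14, so the epimer mixture is inconsequential.

**Step 14**
Reactants: 24; 25 N-bromosuccinimide
Product: 26 methyl (2Z,4S)-2-(bromomethyl)-5-[(2R)-5-{(2R,3S)-3-[(tert-butyldimethylsilyl)oxy]-4-[(4-methoxybenzyl)oxy]butan-2-yl}-2-methyl-3-oxo-2,3-dihydrofuran-2-yl]-4-[(triethylsilyl)oxy]pent-2-enoate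
Conditions: NBS/Me2S (pre-mixed), CH2Cl2, −20 → 0 °C
Reagents that add atoms: N-bromosuccinimide, O=C1CCC(=O)N1Br
Why: The Corey–Kim bromosulfonium reagent converts the Baylis–Hillman alcohol to the rearranged (Z)-allylic bromide by SN2′ substitution under acid-free conditions that spare the silyl ethers.

**Step 15**
Reactants: 26
Product: 27 methyl (2Z,4S)-2-(bromomethyl)-5-[(2R)-5-{(2R,3S)-3-[(tert-butyldimethylsilyl)oxy]-4-hydroxybutan-2-yl}-2-methyl-3-oxo-2,3-dihydrofuran-2-yl]-4-[(triethylsilyl)oxy]pent-2-enoate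
Conditions: DDQ, CH2Cl2/pH 7 buffer, 0 °C
Reagents that add atoms: none
Why: Oxidative PMB cleavage is orthogonal to TES, TBS, the allylic bromide and the enoate.

**Step 16**
Reactants: 27
Product: 28 methyl (2Z,4S)-2-(bromomethyl)-5-[(2R)-5-{(2R,3S)-3-[(tert-butyldimethylsilyl)oxy]-4-oxobutan-2-yl}-2-methyl-3-oxo-2,3-dihydrofuran-2-yl]-4-[(triethylsilyl)oxy]pent-2-enoate
Conditions: Dess–Martin periodinane, NaHCO3, CH2Cl2, 0 °C → rt; used crude
Reagents that add atoms: none
Why: Buffered Dess–Martin oxidation gives the α-silyloxy C6 aldehyde without epimerising C5.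

**Step 17**
Reactants: 28
Product: 29 (4R,5S,6S,7S,8S,10R)-5-[(tert-butyldimethylsilyl)oxy]-1-oxo-8-[(triethylsilyl)oxy]-3,10-epoxygermacra-2,11(13)-dien-12,6-olide (the 7S label is a CIP priority effect of the O8–Si group; the geometry is the same as 7R in 30–33)
Conditions: CrCl2 (10 equiv), THF, syringe-pump addition to 2 mM, rt; aq. NH4Cl; PPTS (cat.), benzene, 40 °C if any hydroxy ester remains
Reagents that add atoms: none
Why: Intramolecular Barbier/Nozaki–Hiyama-type 2-(alkoxycarbonyl)allylation: the allyl-Cr(III) species adds through its γ-carbon (C7) to the C6 aldehyde in a chair transition state with C5 and C8 pseudo-equatorial (anti, hence the trans-fused lactone after in-situ lactonisation); the 6S,7S face selectivity is expected from the C8 stereocentre and the furanone tether but is not secured (the α-OTBS Felkin preference at C5 may oppose it, see risks).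

**Step 18**
Reactants: 29
Product: 30 (4R,5S,6S,7R,8S,10R)-5-[(tert-butyldimethylsilyl)oxy]-8-hydroxy-1-oxo-3,10-epoxygermacra-2,11(13)-dien-12,6-olide
Conditions: HF·pyridine, pyridine, THF, 0 °C
Reagents that add atoms: none
Why: A secondary TES ether is cleaved much faster than the hindered secondary TBS ether under buffered HF.

**Step 19**
Reactants: 30; 31 angelic acid
Product: 32 (4R,5S,6S,7R,8S,10R)-8-(angeloyloxy)-5-[(tert-butyldimethylsilyl)oxy]-1-oxo-3,10-epoxygermacra-2,11(13)-dien-12,6-olide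
Conditions: angelic acid, 2,4,6-trichlorobenzoyl chloride, Et3N, toluene, rt; then 30, toluene, 75 °C (no DMAP)
Reagents that add atoms: angelic acid, C/C=C(/C)C(=O)O
Why: Yamaguchi mixed-anhydride esterification without a nucleophilic catalyst acylates O8 while avoiding the addition–elimination route that isomerises angelate to tiglate.

**Step 20**
Reactants: 32
Product: 33 Rufescenolide B
Conditions: HF·pyridine, THF/pyridine, 0 °C → rt
Reagents that add atoms: none
Why: Fluoride-mediated removal of the TBS ether under mildly acidic conditions that leave the angelate, α-methylene lactone and furanone untouched.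

## Compound list
1 | (R)-but-3-yn-2-ol | C#C[C@@H](C)O | starting material
2 | methanesulfonyl chloride | CS(=O)(=O)Cl | starting material (reagent)
3 | (R)-but-3-yn-2-yl methanesulfonate | C#C[C@@H](C)OS(C)(=O)=O | intermediate
4 | 2-[(4-methoxybenzyl)oxy]acetaldehyde | O=CCOCc1ccc(OC)cc1 | starting material
5 | (2S,3S)-1-[(4-methoxybenzyl)oxy]-3-methylpent-4-yn-2-ol | C#C[C@H](C)[C@H](O)COCc1ccc(OC)cc1 | intermediate
6 | tert-butyldimethylsilyl triflate | CC(C)(C)[Si](C)(C)OS(=O)(=O)C(F)(F)F | starting material (reagent)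
7 | tert-butyl({(2S,3S)-1-[(4-methoxybenzyl)oxy]-3-methylpent-4-yn-2-yl}oxy)dimethylsilane | C#C[C@H](C)[C@H](O[Si](C)(C)C(C)(C)C)COCc1ccc(OC)cc1 | intermediate
8 | ethyl (S)-lactate | CCOC(=O)[C@H](C)O | starting material
9 | N,O-dimethylhydroxylamine hydrochloride | CNOC.Cl | starting material (reagent)
10 | (S)-2-hydroxy-N-methoxy-N-methylpropanamide | C[C@H](O)C(=O)N(C)OC | intermediate
11 | chlorotriethylsilane | CC[Si](Cl)(CC)CC | starting material (reagent)
12 | (S)-N-methoxy-N-methyl-2-[(triethylsilyl)oxy]propanamide | C[C@H](O[Si](CC)(CC)CC)C(=O)N(C)OC | intermediate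
13 | (2S,6S,7S)-7-(TBS-oxy)-8-(PMB-oxy)-6-methyl-2-(TES-oxy)oct-4-yn-3-one | C[C@H](O[Si](CC)(CC)CC)C(=O)C#C[C@H](C)[C@H](O[Si](C)(C)C(C)(C)C)COCc1ccc(OC)cc1 | intermediate
14 | (2S)-5-[(2R,3S)-3-(TBS-oxy)-4-(PMB-oxy)butan-2-yl]-2-methylfuran-3(2H)-one | C[C@@H]1OC(=CC1=O)[C@H](C)[C@H](O[Si](C)(C)C(C)(C)C)COCc2ccc(OC)cc2 | intermediate
15 | triisopropylsilyl triflate | CC(C)[Si](OS(=O)(=O)C(F)(F)F)(C(C)C)C(C)C | starting material (reagent)
16 | ({5-[(2R,3S)-3-(TBS-oxy)-4-(PMB-oxy)butan-2-yl]-2-methylfuran-3-yl}oxy)triisopropylsilane | Cc1oc(cc1O[Si](C(C)C)(C(C)C)C(C)C)[C@H](C)[C@H](O[Si](C)(C)C(C)(C)C)COCc2ccc(OC)cc2 | intermediate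
17 | acrolein | C=CC=O | starting material
18 | 3-[(2R)-5-{(2R,3S)-3-(TBS-oxy)-4-(PMB-oxy)butan-2-yl}-2-methyl-3-oxo-2,3-dihydrofuran-2-yl]propanal | O=CCC[C@@]1(C)OC(=CC1=O)[C@H](C)[C@H](O[Si](C)(C)C(C)(C)C)COCc2ccc(OC)cc2 | intermediate
19 | nitrosobenzene | O=Nc1ccccc1 | starting material (reagent)
20 | (2R)-2-[(2S)-2,3-dihydroxypropyl]-5-{(2R,3S)-3-(TBS-oxy)-4-(PMB-oxy)butan-2-yl}-2-methylfuran-3(2H)-one | OC[C@@H](O)C[C@@]1(C)OC(=CC1=O)[C@H](C)[C@H](O[Si](C)(C)C(C)(C)C)COCc2ccc(OC)cc2 | intermediate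
21 | (2R)-2-{(2S)-2,3-bis(TES-oxy)propyl}-5-{(2R,3S)-3-(TBS-oxy)-4-(PMB-oxy)butan-2-yl}-2-methylfuran-3(2H)-one | CC[Si](CC)(CC)OC[C@@H](O[Si](CC)(CC)CC)C[C@@]1(C)OC(=CC1=O)[C@H](C)[C@H](O[Si](C)(C)C(C)(C)C)COCc2ccc(OC)cc2 | intermediate
22 | (2S)-3-[(2R)-5-{(2R,3S)-3-(TBS-oxy)-4-(PMB-oxy)butan-2-yl}-2-methyl-3-oxo-2,3-dihydrofuran-2-yl]-2-(TES-oxy)propanal | O=C[C@@H](O[Si](CC)(CC)CC)C[C@@]1(C)OC(=CC1=O)[C@H](C)[C@H](O[Si](C)(C)C(C)(C)C)COCc2ccc(OC)cc2 | intermediate
23 | methyl acrylate | C=CC(=O)OC | starting material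
24 | methyl (3RS,4S)-3-hydroxy-2-methylidene-5-[(2R)-furanonyl]-4-(TES-oxy)pentanoate (furanonyl as in 22) | COC(=O)C(=C)C(O)[C@@H](O[Si](CC)(CC)CC)C[C@@]1(C)OC(=CC1=O)[C@H](C)[C@H](O[Si](C)(C)C(C)(C)C)COCc2ccc(OC)cc2 | intermediate
25 | N-bromosuccinimide | O=C1CCC(=O)N1Br | starting material (reagent)
26 | methyl (2Z,4S)-2-(bromomethyl)-5-[(2R)-5-{(2R,3S)-3-(TBS-oxy)-4-(PMB-oxy)butan-2-yl}-2-methyl-3-oxo-2,3-dihydrofuran-2-yl]-4-(TES-oxy)pent-2-enoate | COC(=O)/C(CBr)=C/[C@@H](O[Si](CC)(CC)CC)C[C@@]1(C)OC(=CC1=O)[C@H](C)[C@H](O[Si](C)(C)C(C)(C)C)COCc2ccc(OC)cc2 | intermediate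
27 | as 26 with a free C6 primary alcohol (4-hydroxybutan-2-yl) | COC(=O)/C(CBr)=C/[C@@H](O[Si](CC)(CC)CC)C[C@@]1(C)OC(=CC1=O)[C@H](C)[C@H](O[Si](C)(C)C(C)(C)C)CO | intermediate
28 | as 26 with a C6 aldehyde (4-oxobutan-2-yl) | COC(=O)/C(CBr)=C/[C@@H](O[Si](CC)(CC)CC)C[C@@]1(C)OC(=CC1=O)[C@H](C)[C@H](O[Si](C)(C)C(C)(C)C)C=O | intermediate
29 | (4R,5S,6S,7S,8S,10R)-5-(TBS-oxy)-8-(TES-oxy)-1-oxo-3,10-epoxygermacra-2,11(13)-dien-12,6-olide | C=C1C(=O)O[C@@H]2[C@@H](O[Si](C)(C)C(C)(C)C)[C@@H](C)C3=CC(=O)[C@@](C)(C[C@H](O[Si](CC)(CC)CC)[C@@H]12)O3 | intermediate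
30 | (4R,5S,6S,7R,8S,10R)-5-(TBS-oxy)-8-hydroxy-1-oxo-3,10-epoxygermacra-2,11(13)-dien-12,6-olide | C=C1C(=O)O[C@@H]2[C@@H](O[Si](C)(C)C(C)(C)C)[C@@H](C)C3=CC(=O)[C@@](C)(C[C@H](O)[C@@H]12)O3 | intermediate
31 | angelic acid, (Z)-2-methylbut-2-enoic acid | C/C=C(/C)C(=O)O | starting material
32 | (4R,5S,6S,7R,8S,10R)-8-(angeloyloxy)-5-(TBS-oxy)-1-oxo-3,10-epoxygermacra-2,11(13)-dien-12,6-olide | C=C1C(=O)O[C@@H]2[C@@H](O[Si](C)(C)C(C)(C)C)[C@@H](C)C3=CC(=O)[C@@](C)(C[C@H](OC(=O)/C(C)=C\C)[C@@H]12)O3 | intermediate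
33 | Rufescenolide B, (4R,5S,6S,7R,8S,10R)-8-(angeloyloxy)-5-hydroxy-1-oxo-3,10-epoxygermacra-2,11(13)-dien-12,6-olide | C=C1C(=O)O[C@@H]2[C@@H](O)[C@@H](C)C3=CC(=O)[C@@](C)(C[C@H](OC(=O)/C(C)=C\C)[C@@H]12)O3 | target

(TBS = tert-butyldimethylsilyl, TES = triethylsilyl, PMB = 4-methoxybenzyl.)

## Summary
Total steps: 20. Longest linear sequence: 18 (steps 1–3, then 6–20, from (R)-but-3-yn-2-ol).

Three steps most likely to fail, each with a fallback that changes the approach:

1. **Step 9 (proposed new Mukaiyama–Michael addition).** Risks are C4 versus C2 attack, protodesilylation back to 14, and low or reversed selectivity at C10. Fallback (known chemistry): set C10 by Seebach self-regeneration of stereocentres. (S)-Lactic acid and pivalaldehyde give the cis-dioxolanone; LDA/allyl bromide alkylates with retention to give the correct C10 configuration. The product is converted to the O-TES Weinreb amide, coupled with the acetylide of 7 and cyclised with Au as in steps 6–7 to the 2-allyl-2-methylfuranone. 9-BBN/NaBO3 hydroboration then Dess–Martin oxidation gives the same aldehyde 18.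

2. **Step 17 (Cr-mediated macrocyclisation).** Risks are oligomerisation, strain in closing the ring onto the pre-formed furanone, and the wrong C6/C7 diastereomer. Fallback: change the ring-forming bond and order. Form the lactone first by an intermolecular chelation-controlled In- or Zn-mediated Barbier reaction of a C2–C6 alkynyl aldehyde (O5-PMB) with a C7–C10 bromo-enoate fragment carrying the Seebach-derived C10 centre, so that C6/C7 are assigned and purified on an acyclic system. Then close the 10-membered ring at C1–C2 by intramolecular Nozaki–Hiyama–Kishi addition of the iodoalkyne to a C1 aldehyde, oxidise to the ynone, and form the furanone last by Au-catalysed transannular cyclisation.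

3. **Step 19 (angeloylation of the hindered C8-OH).** Risks are angelate-to-tiglate isomerisation and lactone migration to O8 on heating. Fallback: build the Z-alkene on the substrate instead of transferring it. Esterify O8 with 2-[bis(2,2,2-trifluoroethoxy)phosphoryl]propanoic acid (EDC, DMAP, rt), then run a Still–Gennari olefination with acetaldehyde (KHMDS, 18-crown-6, THF, −78 °C) to give the (Z)-2-methylbut-2-enoate directly.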